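(The earlier runs and the new flask stem from a simulated flask from invented constants; noise was put on by code.)

**Question:** What is the easy step here?

**Answer:** X, the limiting reagent by charge, starts at 0.14 M in both new flasks, and the part reacted is asked, so I count halvings of X, that is, half-lives passed.

| flask | X | L | remark | time |
|---|---|---|---|---|
| spring | 0.14 M | 1.5 equiv | run made earlier |  |
| winter | 0.14 M | 1.8 equiv | run made earlier |  |
| dawn | 0.14 M | 2 equiv | run made earlier |  |
| ochre | 0.14 M | 2.40 equiv |  | 10 min |
| teal | 0.14 M | 1.20 equiv |  | 10 min |

| run | time / min | X / % | Z / % |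
|---|---|---|---|
| spring | 0.417 | 89 | 9 |
| spring | 0.833 | 83 | 21 |
| spring | 1.33 | 74 | 23 |
| spring | 2.50 | 65 | 39 |
| spring | 5.00 | 51 | 44 |
| winter | 1.00 | 73 | 29 |
| winter | 2.00 | 60 | 38 |
| winter | 3.00 | 56 | 44 |
| winter | 4.00 | 50 | 55 |
| winter | 5.00 | 48 | 53 |
| dawn | 0.417 | 88 | 18 |
| dawn | 0.833 | 77 | 25 |
| dawn | 1.33 | 69 | 35 |
| dawn | 2.50 | 48 | 48 |
| dawn | 5.00 | 43 | 58 |

(readings scatter by 2 percentage points)

- part of the X that has reacted at the end, ochre
- part of the X that has reacted at the end, teal
- what raising the equivalents of L from its lowest to its highest value here does to the part of the X that has reacted (changes below 5 percentage points count as none) (it falls / it rises / no change)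

- steps that have been proposed: X + L -> G + Z; L + G <-> Q; L <-> J

**Question:** What do the runs give at 5.00 min?

**Answer:** Halvings per equivalent of L are 0.648 in spring, 0.588 in winter and 0.609 in dawn. Their mean is 0.615, so I take the count as proportional to L.

**Question:** But you need 10 min. Does doubling the time double the count?

**Answer:** Not in these readings. From 2.50 min to 5.00 min it grew by a factor of 1.56 in spring and 1.15 in dawn, with a mean of 1.36. This is the weak spot: the two factors differ widely, and I carry their mean one doubling beyond the readings.

**Question:** What do you commit to?

**Answer:** My estimate of the halvings of X per equivalent of L in 10 min is 0.834. Ochre then gets 2.00 halvings, so I expect 75.0% reacted, and teal gets 1.00, so I expect 50.0% reacted.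

The forecast gives 70% for ochre and 50% for teal, and its answer on raising L is "it rises", reasoning: “This fits by-product G sequestering a second L as Q”. My ochre figure is higher than the forecast's.

The flasks give 79.2% for ochre and 49.1% for teal, and the answer on raising L is "it rises", by 30 percentage points.

    X + L → G + Z (k = 1.60 /M/min)
    L + G ⇌ Q, settled at all times (K = 190 /M)
    L ⇌ J (K = 1.20, k = 0.200 /min)

Counted the same way, ochre made 0.945 halvings per equivalent and teal 0.812, against my 0.834. In ochre, the path from L to J had 92% of its turnover up to 10 min behind it at 2.00 min, the path from X and L 61%. Between 5.00 min and 10.0 min, ochre's J fell from 0.0848 M to 0.0747 M, Q rose from 0.0875 M to 0.100 M, and X went from 32.8% to 20.8%.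

With 0.960 equiv of L in the ochre recipe, 0.834 gives 0.801 halvings, so 42.6% reacted. That flask gives 41.1%.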